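(Readings and results were generated by integration for an exercise.)

**The question.** I wanted to know how this flask divides its substrate between side product A and target, early and at the end, and which of them leads.

the same everywhere: substrate 0.50 M

|  | reagent | remark | time |
|---|---|---|---|
| amber | 0.55 M | the very flask that is asked about, followed so far |  |
| green | 0.83 M | run made earlier |  |
| flask | 0.550 M |  | 12 min |

- amber (time / min: side product A / %, target / %, substrate / %): 0.167: 0.8, 4.0, 88.7; 0.500: 5.9, 14.7, 74.2; 0.833: 7.2, 21.8, 61.3; 1.33: 10.7, 33.2, 49.7; 2.00: 14.0, 44.7, 33.4; 2.50: 14.8, 49.3, 28.5
- green (time / min: side product A / %, target / %, substrate / %): 0.500: 8.7, 13.0, 71.1; 1.50: 15.8, 34.0, 42.4; 3.00: 22.9, 51.4, 19.7; 5.00: 28.6, 61.8, 7.2; 6.00: 27.9, 62.9, 4.6; 8.00: 29.8, 64.8, 0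

(each reading ± 1 percentage point)

- percent here means substrate units held: one side product B counts as two
- steps under discussion: substrate <-> intermediate; intermediate -> target; reagent + intermediate -> side product A; substrate + intermediate -> side product B

* share of side product A in side product A plus target at 6.0 s
* share of side product A in side product A plus target at 12 min
* which of side product A and target there is more of at 12 min

**Fastest rung.** Under discussion were these steps: substrate passes reversibly to intermediate, which gives target by itself, side product A with reagent, and side product B with substrate. In the amber run 6.50% of the charge was already unaccounted for at 0.167 min, earlier than the 1.33 min at which substrate stood near half.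

**Slowest rung.** Taking one reagent per side product A, amber had spent 13.5% of its own charge by 2.50 min, less than the 71.5% of substrate gone, so I expected the division to drift slowly.

**Split constant.** Both products leave the intermediate, so on these steps its level cancels from their ratio, and c(reagent) remains. Dividing each run's last ratio by its mean c(reagent), I read 0.585 M⁻¹ from amber and 0.609 M⁻¹ from green. I carried their mean, 0.597 M⁻¹: the split constant, side product A formed per target formed, per molar of reagent, a selectivity factor.

**Both ends.** At 6.0 s I took c(reagent) as charged, which gave me a share of 24.7%. For the end I took green's two products together, 94.6%, and let the early share set the reagent spent. My mean c(reagent) then came to 0.492 M and my share to 22.7%, below half, so I put target ahead.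

**The forecast.** It gave 24.7% (22% to 27.5%) and 23% (21% to 25%), with target ahead, and it started from the words “Side product A and target both come from the intermediate”. My late share was lower than its figure.

**The result.** The flask gave 24.5% and 22.6%, with target ahead at 73.6% against 21.5%. The forecast held on all three.

    substrate ⇌ intermediate (K = 0.140, k = 0.0230 s⁻¹)
    intermediate → target (k = 0.0710 s⁻¹)
    reagent + intermediate → side product A (k = 0.0420 M⁻¹ s⁻¹)
    substrate + intermediate → side product B (k = 0.00980 M⁻¹ s⁻¹)

In this flask substrate, the limiting reagent, was down to 0.341% at 12.0 min, while 80.4% of the reagent charge remained. For the neighbouring flask, charged with 0.94 M of reagent, I used the same split constant and reckoned 35.9% early and 33.8% late. It gave 35.7% and 33.6%, and ended at 12.0 min with 63.6% target against 32.2% side product A.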